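**Plan**
1. Retrosynthetic cuts, in order: the allyl aryl ether O5–C1′ (chain off); the lactone back to a phthalic diester (C3 returned to ester level); then C5–C6 and C3a–C7a of the benzene ring.
2. Enabling feature: all six benzene carbons of the isobenzofuran-1(3H)-one are substituted. C3a and C7a carry the carboxyl-derived carbons C3 and C1, C4/C5/C6 carry oxygen, and C7 carries H. Nucleophilic sites (C3a, C5) and electrophilic sites (C6, C7a) therefore alternate, and the ring divides into a 4-alkoxyacetoacetate (C3–C3a–C4–C5) and MeO2C–CO–CH=C(OMe)2 (C1–C7a–C7–C6).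
3. Forward order: the benzene ring comes first, by a TiCl4-mediated [3+3] cyclocondensation. O5 is held as a benzyl ether, because an allyl vinyl ether, a polyene and a tertiary carbinol would not tolerate TiCl4. The lactone ring comes second (exposed ester masked as carboxylate, hindered ester reduced), and the chain is joined last at O5.
4. Chain: (2E,6E)-farnesol, with formal Markovnikov hydration of the terminal alkene through bromohydrin, epoxide and hydride opening, then conversion to the allylic bromide.
5. Stereochemistry: the target has no stereocentre. Both E alkenes come with farnesol and no step touches them. The transient C10 centre of the chain is racemic and is erased.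

Key step: step 5

Remark: locants C1–C7a follow isobenzofuran-1(3H)-one numbering (C1 lactone carbonyl, O2, C3 methylene, C4 OH, C5 O-chain, C6 OMe, C7 H). The bromohydrin and the epoxides of the chain are racemic. Titanium- or silicon-bound intermediates of the key step are drawn in their metal-free keto forms.

**Step 1**
Reactants: 1 methyl 4-chloroacetoacetate; 2 benzyl alcohol
Product: 3 methyl 4-(benzyloxy)-3-oxobutanoate
Conditions: NaH (2.2 equiv), THF, 0 → 20 °C; then 1 M HCl
Reagents that add atoms: none
Why: Williamson-type SN2 displacement, in which the first equivalent of NaH stores the β-keto ester as its enolate (shielding ketone and ester) while sodium benzyloxide displaces the primary α-keto chloride.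

**Step 2**
Reactants: 3 methyl 4-(benzyloxy)-3-oxobutanoate
Product: 4 methyl 4-(benzyloxy)-3-(trimethylsilyloxy)but-2-enoate (geometry immaterial)
Conditions: Me3SiCl, Et3N, toluene, 20 °C; filtration under argon
Reagents that add atoms: chlorotrimethylsilane, C[Si](C)(C)Cl
Why: Silyl enol ether formation by soft enolisation of a β-keto ester should give the conjugated 3-silyloxy enoate, whose geometry has no consequence later.

**Step 3**
Reactants: 4 methyl 4-(benzyloxy)-3-(trimethylsilyloxy)but-2-enoate
Product: 5 4-(benzyloxy)-1-methoxy-1,3-bis(trimethylsilyloxy)buta-1,3-diene (geometry of both enol ethers immaterial)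
Conditions: LiN(iPr)2, THF, −78 °C; Me3SiCl, −78 → 20 °C; filtration under argon, used crude
Reagents that add atoms: chlorotrimethylsilane, C[Si](C)(C)Cl
Why: Kinetic γ-deprotonation and O-silylation of the extended ester enolate is the standard second stage of 1,3-bis(silyloxy)diene synthesis, and a benzyl ether at the deprotonated carbon offers no [2,3]- or [3,3]-sigmatropic escape.

**Step 4**
Reactants: 6 1,1-dimethoxyethene; 7 methyl chlorooxoacetate
Product: 8 methyl 4,4-dimethoxy-2-oxobut-3-enoate
Conditions: Et3N, Et2O, 0 → 20 °C; filtration, short-path distillation (no aqueous work-up)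
Reagents that add atoms: none
Why: C-acylation of an electron-rich ketene acetal by an acid chloride (addition, then loss of HCl to Et3N) gives the push-pull β,β-dimethoxy enone, and the acid chloride has no α-hydrogen, so no ketene pathway competes.

**Step 5**
Reactants: 5 4-(benzyloxy)-1-methoxy-1,3-bis(trimethylsilyloxy)buta-1,3-diene; 8 methyl 4,4-dimethoxy-2-oxobut-3-enoate
Product: 11 dimethyl 4-(benzyloxy)-3-hydroxy-5-methoxyphthalate, via open-chain vinylogous ester 9 (not isolated), via cyclic aldol 10 (not isolated)
Conditions: TiCl4 (1.1 equiv), 4 Å molecular sieves, CH2Cl2, −78 → 20 °C; then H2O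
Reagents that add atoms: none
Why: TiCl4 chelates the keto ester unit of 8, whose two methoxy groups push the positive character onto the acetal carbon (future C6), and the benzyloxy-bearing terminus of 5 (future C5) adds there in a Mukaiyama–Michael step, loss of one methoxy group giving vinylogous ester 9. The central carbon of the former diene (future C3a), still a silyl ketene acetal or titanium enolate, then attacks the chelated ketone (future C7a) in an intramolecular Mukaiyama aldol, a 6-(enolexo)-exo-trig closure that forms the six-membered carbocycle 10, and loss of water followed by enolisation of the C4 ketone turns it into the benzene ring of 11. The closest known reaction type is the TiCl4-mediated formal [3+3] cyclocondensation of 1,3-bis(silyloxy)buta-1,3-dienes with 3-alkoxy- and 3,3-dialkoxy-enones, known for 4-alkoxy dienes, for 4,4-dimethoxy enones and for 4-alkoxy-2-oxobut-3-enoates, so only the pairing is new. No stereocentre is kept: the centres of 9 and 10 vanish on aromatisation, and the enol ether geometries do not matter because the push-pull alkene of 9 rotates easily once coordinated. The selectivity needed is orientation (terminus to the acetal carbon, central carbon to the ketone; the reverse pairing would give a terephthalate) and C- rather than O-closure; the first is secured by the much higher nucleophilicity of the diene terminus together with the vinylogous deactivation of the ketone in 8, the second by the oxophilic, chelating TiCl4, which keeps the ketone activated. A benzyl ether cannot ionise to an allyl cation or undergo a sigmatropic shift here, and any benzyl group lost to the Lewis acid would be put back in step 6.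

**Step 6**
Reactants: 11 dimethyl 4-(benzyloxy)-3-hydroxy-5-methoxyphthalate
Product: 12 dimethyl 3,4-bis(benzyloxy)-5-methoxyphthalate
Conditions: BnBr, K2CO3, DMF, 60 °C
Reagents that add atoms: benzyl bromide, BrCc1ccccc1
Why: Williamson etherification of the salicylate-type phenol removes the acidic OH, so that no phenoxide deactivates the neighbouring ester in step 8, and both benzyl groups leave together in step 9.

**Step 7**
Reactants: 12 dimethyl 3,4-bis(benzyloxy)-5-methoxyphthalate
Product: 13 3,4-bis(benzyloxy)-5-methoxy-2-(methoxycarbonyl)benzoic acid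
Conditions: KOH (1.5 equiv), MeOH–H2O, 50 °C; then 1 M HCl
Reagents that add atoms: potassium hydroxide, [K+].[OH-]
Why: Sterically controlled mono-saponification (BAc2), since the C1 ester has C6–H as one ortho neighbour, the C2 ester is blocked on both sides, and the first-formed carboxylate further repels hydroxide from it.

**Step 8**
Reactants: 13 3,4-bis(benzyloxy)-5-methoxy-2-(methoxycarbonyl)benzoic acid
Product: 15 4,5-bis(benzyloxy)-6-methoxyisobenzofuran-1(3H)-one, via hydroxy acid 14 (not isolated)
Conditions: LiEt3BH (3.5 equiv), THF, 0 → 40 °C; then 2 M HCl, 20 °C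
Reagents that add atoms: none
Why: Chemoselective hydride reduction of an ester beside a lithium carboxylate that LiEt3BH leaves alone, followed by acid-catalysed 5-exo-trig lactonisation, places the CH2 at C3a next to O4, whereas direct reduction of diester 12 would take the exposed ester and give the isomeric phthalide.

**Step 9**
Reactants: 15 4,5-bis(benzyloxy)-6-methoxyisobenzofuran-1(3H)-one
Product: 16 4,5-dihydroxy-6-methoxyisobenzofuran-1(3H)-one
Conditions: H2 (1 atm), Pd/C (10%), EtOAc–MeOH, 20 °C
Reagents that add atoms: none
Why: Catalytic hydrogenolysis of benzyl aryl ethers under neutral conditions at atmospheric pressure should leave the lactone and the aryl methyl ether untouched.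

**Step 10**
Reactants: 17 (2E,6E)-farnesol
Product: 18 (2E,6E)-farnesyl acetate
Conditions: Ac2O, pyridine, DMAP (cat.), CH2Cl2, 0 → 20 °C
Reagents that add atoms: acetic anhydride, CC(=O)OC(C)=O
Why: DMAP-catalysed acetylation protects the alcohol and lowers the nucleophilicity of the C2=C3 alkene for the next step.

**Step 11**
Reactants: 18 (2E,6E)-farnesyl acetate
Product: 19 (2E,6E)-10-bromo-11-hydroxy-3,7,11-trimethyldodeca-2,6-dien-1-yl acetate (racemic)
Conditions: NBS (1.05 equiv), THF–H2O, 0 °C
Reagents that add atoms: N-bromosuccinimide, O=C1CCC(=O)N1Br; water, O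
Why: Bromohydrin formation in aqueous medium is known to favour the exposed terminal trisubstituted alkene of farnesyl esters, with Markovnikov attack of water at C11, and the new C10 centre is racemic and removed in step 13.

**Step 12**
Reactants: 19 (2E,6E)-10-bromo-11-hydroxy-3,7,11-trimethyldodeca-2,6-dien-1-yl acetate
Product: 21 (2E,6E)-10,11-epoxy-3,7,11-trimethyldodeca-2,6-dien-1-ol (racemic), via epoxy acetate 20 (not isolated)
Conditions: K2CO3, MeOH, 20 °C
Reagents that add atoms: none
Why: Intramolecular Williamson closure of the bromohydrin to the epoxide is followed in the same flask by base-catalysed transesterification of the acetate with methanol.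

**Step 13**
Reactants: 21 (2E,6E)-10,11-epoxy-3,7,11-trimethyldodeca-2,6-dien-1-ol
Product: 22 (2E,6E)-3,7,11-trimethyldodeca-2,6-diene-1,11-diol
Conditions: LiAlH4, THF, 0 → 40 °C; then H2O, aq. NaOH
Reagents that add atoms: none
Why: SN2 hydride opening of the trisubstituted epoxide at the less substituted C10 delivers the tertiary alcohol and erases the stereocentre, while unactivated trisubstituted alkenes are inert to LiAlH4.

**Step 14**
Reactants: 22 (2E,6E)-3,7,11-trimethyldodeca-2,6-diene-1,11-diol
Product: 23 (6E,10E)-12-bromo-2,6,10-trimethyldodeca-6,10-dien-2-ol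
Conditions: CBr4, PPh3, CH2Cl2, −20 → 0 °C; used at once
Reagents that add atoms: tetrabromomethane, BrC(Br)(Br)Br
Why: In the Appel reaction the primary allylic alcohol forms the alkoxyphosphonium salt and is displaced by bromide in SN2 fashion with retention of alkene geometry, whereas the tertiary alcohol is too hindered to engage at low temperature.

**Step 15**
Reactants: 16 4,5-dihydroxy-6-methoxyisobenzofuran-1(3H)-one; 23 (6E,10E)-12-bromo-2,6,10-trimethyldodeca-6,10-dien-2-ol
Product: 24 farnesylemefuranone E, 4-hydroxy-5-{[(2E,6E)-11-hydroxy-3,7,11-trimethyldodeca-2,6-dien-1-yl]oxy}-6-methoxyisobenzofuran-1(3H)-one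
Conditions: KHCO3 (1.1 equiv), DMF, 20 → 40 °C, slight excess of 16
Reagents that add atoms: none
Why: Site-selective Williamson etherification, since O5–H is para to C7a and its lactone carbonyl and is thus the more acidic phenol, so only it is deprotonated by the weak base (as in the known para-selective O-alkylation of gallates and 3,4-dihydroxybenzaldehyde), and SN2 at the primary allylic bromide keeps both E alkenes.

**Compound list**
1 | methyl 4-chloroacetoacetate | COC(=O)CC(=O)CCl | starting material
2 | benzyl alcohol | OCc1ccccc1 | starting material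
3 | methyl 4-(benzyloxy)-3-oxobutanoate | COC(=O)CC(=O)COCc1ccccc1 | intermediate
4 | methyl 4-(benzyloxy)-3-(trimethylsilyloxy)but-2-enoate | COC(=O)C=C(COCc1ccccc1)O[Si](C)(C)C | intermediate
5 | 4-(benzyloxy)-1-methoxy-1,3-bis(trimethylsilyloxy)buta-1,3-diene | COC(O[Si](C)(C)C)=CC(O[Si](C)(C)C)=COCc1ccccc1 | intermediate
6 | 1,1-dimethoxyethene | C=C(OC)OC | starting material
7 | methyl chlorooxoacetate | COC(=O)C(Cl)=O | starting material
8 | methyl 4,4-dimethoxy-2-oxobut-3-enoate | COC(=O)C(=O)C=C(OC)OC | intermediate
9 | dimethyl 5-(benzyloxy)-4-methoxy-2,6-dioxooct-3-enedioate (racemic, not isolated) | COC(=O)C(=O)C=C(OC)C(OCc1ccccc1)C(=O)CC(=O)OC | intermediate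
10 | dimethyl 4-(benzyloxy)-1-hydroxy-5-methoxy-3-oxocyclohex-5-ene-1,2-dicarboxylate (diastereomer mixture, not isolated) | COC(=O)C1(O)C=C(OC)C(OCc2ccccc2)C(=O)C1C(=O)OC | intermediate
11 | dimethyl 4-(benzyloxy)-3-hydroxy-5-methoxyphthalate | COC(=O)c1cc(OC)c(OCc2ccccc2)c(O)c1C(=O)OC | intermediate
12 | dimethyl 3,4-bis(benzyloxy)-5-methoxyphthalate | COC(=O)c1cc(OC)c(OCc2ccccc2)c(OCc2ccccc2)c1C(=O)OC | intermediate
13 | 3,4-bis(benzyloxy)-5-methoxy-2-(methoxycarbonyl)benzoic acid | COC(=O)c1c(OCc2ccccc2)c(OCc2ccccc2)c(OC)cc1C(=O)O | intermediate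
14 | 3,4-bis(benzyloxy)-2-(hydroxymethyl)-5-methoxybenzoic acid (not isolated) | OCc1c(OCc2ccccc2)c(OCc2ccccc2)c(OC)cc1C(=O)O | intermediate
15 | 4,5-bis(benzyloxy)-6-methoxyisobenzofuran-1(3H)-one | COc1cc2c(c(OCc3ccccc3)c1OCc1ccccc1)COC2=O | intermediate
16 | 4,5-dihydroxy-6-methoxyisobenzofuran-1(3H)-one | COc1cc2c(c(O)c1O)COC2=O | intermediate
17 | (2E,6E)-farnesol | OC/C=C(\C)CC/C=C(\C)CCC=C(C)C | starting material
18 | (2E,6E)-farnesyl acetate | CC(=O)OC/C=C(\C)CC/C=C(\C)CCC=C(C)C | intermediate
19 | (2E,6E)-10-bromo-11-hydroxy-3,7,11-trimethyldodeca-2,6-dien-1-yl acetate (racemic) | CC(=O)OC/C=C(\C)CC/C=C(\C)CCC(Br)C(C)(C)O | intermediate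
20 | (2E,6E)-10,11-epoxy-3,7,11-trimethyldodeca-2,6-dien-1-yl acetate (racemic, not isolated) | CC(=O)OC/C=C(\C)CC/C=C(\C)CCC1OC1(C)C | intermediate
21 | (2E,6E)-10,11-epoxy-3,7,11-trimethyldodeca-2,6-dien-1-ol (racemic) | OC/C=C(\C)CC/C=C(\C)CCC1OC1(C)C | intermediate
22 | (2E,6E)-3,7,11-trimethyldodeca-2,6-diene-1,11-diol | OC/C=C(\C)CC/C=C(\C)CCCC(C)(C)O | intermediate
23 | (6E,10E)-12-bromo-2,6,10-trimethyldodeca-6,10-dien-2-ol | BrC/C=C(\C)CC/C=C(\C)CCCC(C)(C)O | intermediate
24 | farnesylemefuranone E | COc1cc2c(c(O)c1OC/C=C(\C)CC/C=C(\C)CCCC(C)(C)O)COC2=O | target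

**Count**
Total step count: 15.
Longest linear sequence: 9 steps (1, 2, 3, 5, 6, 7, 8, 9, 15).

**Steps most likely to fail**

Step 5. Three processes could defeat the annulation. The orientation may reverse through direct attack of the diene terminus on the strongly activated keto group. Ring closure may take place through oxygen instead of carbon. Chloride may demethylate the ketene acetal before any C–C bond forms. The fallback builds the benzene ring by a Diels–Alder/aromatisation sequence with a symmetrical dienophile, which has no orientation problem. It sets out from benzyl alcohol 2. Rh2(OAc)4-catalysed O–H insertion of commercial ethyl 2-diazo-3-oxobutanoate would give ethyl 2-(benzyloxy)-3-oxobutanoate F1. HC(OMe)3 with catalytic H2SO4 would give ethyl 2-(benzyloxy)-3-methoxybut-2-enoate F2. LiN(iPr)2 followed by Me3SiCl would give 2-(benzyloxy)-1-ethoxy-3-methoxy-1-(trimethylsilyloxy)buta-1,3-diene F3. Heating with dimethyl acetylenedicarboxylate in toluene would give dimethyl 4-(benzyloxy)-3-ethoxy-5-methoxy-3-(trimethylsilyloxy)cyclohexa-1,4-diene-1,2-dicarboxylate F4. This adduct loses ethanol and, on mild acidic work-up, the silyl group, and the fallback comes back to the route at 11.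

Step 15. Discrimination between the two neighbouring phenolic oxygens may be poor, and double alkylation may occur. The fallback attaches the chain before the lactone exists, at a stage where the competing hydroxyl is locked in a hydrogen bond to an ester. It sets out from 11. Hydrogenolysis (H2, Pd/C) would give dimethyl 3,4-dihydroxy-5-methoxyphthalate F5. Its free C4 hydroxyl (para to the C1 ester) would be alkylated with bromide 23 (KHCO3, DMF) to give dimethyl 3-hydroxy-4-{[(2E,6E)-11-hydroxy-3,7,11-trimethyldodeca-2,6-dien-1-yl]oxy}-5-methoxyphthalate F6. LiOH would cleave the exposed ester to give 3-hydroxy-4-{[(2E,6E)-11-hydroxy-3,7,11-trimethyldodeca-2,6-dien-1-yl]oxy}-5-methoxy-2-(methoxycarbonyl)benzoic acid F7. Excess LiEt3BH would reduce the lithium-chelated salicylate ester to 3-hydroxy-2-(hydroxymethyl)-4-{[(2E,6E)-11-hydroxy-3,7,11-trimethyldodeca-2,6-dien-1-yl]oxy}-5-methoxybenzoic acid F8. This lactonises on acidification with citric acid, and the fallback comes back to the route at 24.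

Step 8. Hydride transfer to an ester that is blocked on both sides and sits next to a negatively charged carboxylate may be slow or incomplete. The fallback replaces selective reduction by full reduction and selective re-oxidation. It sets out from 12. LiAlH4 would reduce both esters to [3,4-bis(benzyloxy)-5-methoxy-1,2-phenylene]dimethanol F9. TEMPO with PhI(OAc)2 would then oxidise the less hindered hydroxymethyl group (the one next to C–H) first. The resulting aldehyde closes to 4,5-bis(benzyloxy)-6-methoxy-1,3-dihydroisobenzofuran-1-ol F10, which is oxidised further in the same flask, and the fallback comes back to the route at 15.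

**Further compounds**
F1 | step 5 | ethyl 2-(benzyloxy)-3-oxobutanoate | CCOC(=O)C(OCc1ccccc1)C(C)=O
F2 | step 5 | ethyl 2-(benzyloxy)-3-methoxybut-2-enoate | CCOC(=O)C(OCc1ccccc1)=C(C)OC
F3 | step 5 | 2-(benzyloxy)-1-ethoxy-3-methoxy-1-(trimethylsilyloxy)buta-1,3-diene | CCOC(O[Si](C)(C)C)=C(OCc1ccccc1)C(=C)OC
F4 | step 5 | dimethyl 4-(benzyloxy)-3-ethoxy-5-methoxy-3-(trimethylsilyloxy)cyclohexa-1,4-diene-1,2-dicarboxylate | CCOC1(O[Si](C)(C)C)C(OCc2ccccc2)=C(OC)CC(C(=O)OC)=C1C(=O)OC
F5 | step 15 | dimethyl 3,4-dihydroxy-5-methoxyphthalate | COC(=O)c1cc(OC)c(O)c(O)c1C(=O)OC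
F6 | step 15 | dimethyl 3-hydroxy-4-{[(2E,6E)-11-hydroxy-3,7,11-trimethyldodeca-2,6-dien-1-yl]oxy}-5-methoxyphthalate | COC(=O)c1cc(OC)c(OC/C=C(\C)CC/C=C(\C)CCCC(C)(C)O)c(O)c1C(=O)OC
F7 | step 15 | 3-hydroxy-4-{[(2E,6E)-11-hydroxy-3,7,11-trimethyldodeca-2,6-dien-1-yl]oxy}-5-methoxy-2-(methoxycarbonyl)benzoic acid | COC(=O)c1c(O)c(OC/C=C(\C)CC/C=C(\C)CCCC(C)(C)O)c(OC)cc1C(=O)O
F8 | step 15 | 3-hydroxy-2-(hydroxymethyl)-4-{[(2E,6E)-11-hydroxy-3,7,11-trimethyldodeca-2,6-dien-1-yl]oxy}-5-methoxybenzoic acid | OCc1c(O)c(OC/C=C(\C)CC/C=C(\C)CCCC(C)(C)O)c(OC)cc1C(=O)O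
F9 | step 8 | [3,4-bis(benzyloxy)-5-methoxy-1,2-phenylene]dimethanol | COc1cc(CO)c(CO)c(OCc2ccccc2)c1OCc1ccccc1
F10 | step 8 | 4,5-bis(benzyloxy)-6-methoxy-1,3-dihydroisobenzofuran-1-ol | COc1cc2c(c(OCc3ccccc3)c1OCc1ccccc1)COC2O
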